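## Structural features

The target is a benzotropolone: a benzene ring (ring B) fused to a seven-membered tropolone ring (ring T). Ring T consists of Ca (bearing flavan 1), Cb (CH), Cc (C=O), Cd (C–OH), the two fusion carbons and Cg (CH). Ring B carries two hydroxyls on the Cd side of the fusion and, on the Cg side, C2 of a (2R,3R)-5,7-dihydroxyflavan-3-ol (flavan 2); Ca carries C2 of a second (2R,3R)-flavan-3-ol (flavan 1) whose O3 is esterified by gallic acid. The four stereocentres form two adjacent pairs, C2/C3 of each flavan, each pair cis; the pairs are remote from each other and must be set independently. Fragile elements are the nine phenols and the tropolone (oxidation, chelation), the two phloroglucinol-type rings A (very nucleophilic at C6/C8), the benzylic C2–O1 ethers (ionisation) and the gallate ester. The real difficulty is ring T: seven carbons with adjacent oxygens at Cc and Cd, attached to a fully substituted edge of ring B, with a carbon on Ca that must become a stereodefined flavan. A second difficulty is telling the two nearly identical 3-hydroxyls apart. The key step uses the fact that ring T without Cb and Cc is the five-membered ring of an indan-1-one, with Cd as ketone carbon and Ca as α-carbon. An ester on Ca (the future C2 of flavan 1) makes Cd–Ca the bond of a β-keto ester into which a two-carbon unit can be inserted, and the Cc methylene formed lies between ketone and alkene and can take the missing oxygen.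

## Logic of the disconnections

**35 ⇐ 34 ⇐ 33.** Ten O–CH2Ph bonds are cut in the last step and one O–Si bond in the step before. Reason: phenols, tropolone and the flavan 2 hydroxyl stay masked until nothing else remains to be done. Gain: all earlier intermediates are neutral, non-chelating and stable to oxidation. Demand: hydrogenolysis must spare the ester, the benzylic ring ethers and the tropolone ring; desilylation must spare the ester.

**33 ⇐ 31 + 32.** The ester C–O bond is cut. Reason: the two flavan hydroxyls differ only in when they are unmasked. Gain: the aroyl part is a bought acid. Demand: in 31 the hydroxyl of flavan 1 must be the only free one, which is why flavan 2 carries a silyl ether from 17 onwards.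

**31 ⇐ 30 ⇐ 29 + 14 ⇐ 28 ⇐ 27 + 11.** C4–C4a (arene to epoxide carbon), O1–C2 (aryl ether, with inversion), the epoxide oxygen, and C2–C3 (vinyl to aldehyde) are cut in turn. Reason: the whole flavan collapses to an aldehyde on Ca plus bought 14 and the C2 unit 11. Gain: two stereocentres come from one reagent-controlled epoxidation. Demand: the epoxidation must pick one carbinol epimer and the vinyl group only; the etherification must invert cleanly; the arene must attack the terminal epoxide carbon.

**27 ⇐ 26 ⇐ 25 ⇐ 24.** Only oxidation levels and one O–benzyl bond change. Reason: the ester is the group that survives the ring expansion, the aldehyde is the group the flavan needs. Gain: no new C–C bond. Demand: the ester must be reduced without touching the ring carbonyl, so it is done on 24 while the tropolone is present as its metal salt, and the benzyl group is put on afterwards.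

**24 ⇐ 22.** The C–O bond at Cc is cut; the 5,6-dione 23 is the link. Reason: 23 is a tautomer of the tropolone, so one oxygenation aromatises ring T. Gain: both ring oxygens are accounted for. Demand: oxidation at Cc and not at the benzylic C9 methylene.

**22 ⇐ 19 + 20 (key).** Cd–Cc and Cb–Ca are cut and Cd–Ca is rejoined. Reason: this removes two carbons and turns the seven-membered ring into a five-membered β-keto ester ring, a standard ring. Gain: one ring size class simpler, and 20 is the simplest possible partner. Demand: the two carbons must enter exactly between ketone carbon and α-carbon.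

**19 ⇐ 17 + 18; 17 ⇐ 16.** The Ca–CO2Me bond and the O–Si bond are cut. Reason: the ester is put on last because a β-keto ester would chelate titanium and compete as an acid in the steps that build flavan 2. Demand: the hydroxyl must be protected without strong base, since base would enolise the ketone; a silyl ether is therefore used instead of a benzyl ether.

**16 ⇐ 15 ⇐ 13 + 14 ⇐ 12 ⇐ 10 + 11.** The same four cuts as for flavan 1. Gain: flavan 2 collapses to an aldehyde on the indanone. Demand: every step must tolerate the aryl ketone, so the vinyl group is added with a reagent that reacts with aldehydes only.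

**10 ⇐ 8 + 9; 8 ⇐ 6; 6 ⇐ 2 + 3; 2 ⇐ 1.** The formyl C–C bond, the C1–C7a bond of the indanone, the side chain and the C–Br bond are cut. Reason for closing the five-membered ring this early: the closure is an electrophilic acylation, which a 1,3,5-trioxygenated ring A would intercept, so it is done before any such ring exists. Gain: the bromine first blocks the position that would otherwise be acylated and then becomes the formyl carbon of flavan 2; the aldehyde carbon of 1 becomes Cg. Demand: the acylation must close ortho to a benzyloxy group without cleaving it.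

## Other disconnections considered

**Alternative 1:** The cut is the O1–C2 bond of flavan 2, made near the end with ring T, flavan 1 and the gallate already in place. In the forward step, camphorsulfonic acid lets the free ring A phenol of a cis-epoxide open the benzylic C–O bond with inversion, which closes the pyran ring and leaves the epoxide oxygen as the C3 hydroxyl of A1.
- In its favour: both stereocentres of flavan 2 would come from one enantioselective epoxidation of a cis-alkene, so no resolution discards half of the material. On this point it is better than the chosen plan, which resolves twice.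
- Also in its favour: the C3 hydroxyl of A1 is born free and already distinct from the galloylated one. This is at least the equal of the silyl ether used here and saves its removal.
- Against it: the carbon that is opened is benzylic to a para-alkoxy arene, so the opening has cation character and the cis relation may erode; 5-exo attack at the other epoxide carbon competes.
- Against it: an asymmetric epoxidation would have to be run on a late intermediate that contains the whole benzotropolone.
- Against it: the step does not make ring T, so a second strategic step is still needed.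
- Comparison: structurally it solves one flavan, whereas the chosen key step solves the seven-membered ring. Mechanistically, an opening at a cation-stabilised carbon is less secure than a Mitsunobu inversion next to an epoxide. In step count the two ways to a flavan are about equal.

**Alternative 2:** The cut is Cb–Ca and Ca–Cg, so Ca alone is removed and a 1,2-dioxygenated dihydronaphthalene remains. In the forward step, dibromocarbene (CHBr3, aqueous NaOH, benzyltriethylammonium chloride) adds to the Cb=Cg styrene bond to give the gem-dibromocyclopropane A2; later loss of bromide opens the three-membered ring to the seven-membered ring with bromine on Ca.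
- In its favour: the oxygens on Cc and Cd are present from the start, so no late oxygenation at Cc is needed. This is better than the chosen plan.
- In its favour: dihalocarbene ring expansion is old, dependable chemistry. The number of skeletal bonds formed in the key step (two) is equal to that of the chosen plan, and neither forms a stereocentre.
- Against it: the carbene is generated in strong base next to two electron-rich arenes and many benzylic ether C–H bonds.
- Against it: the ring opening needs AgBF4 or heat and passes through an allyl cation beside a silyloxy group.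
- Against it: the diol must be oxidised twice to reach the tropolone.
- Against it: the carbon that becomes C2 of flavan 1 is absent and must be added to the vinyl bromide, whereas the chosen key step carries it through as the ester. The six-membered precursor is also longer to make than an indanone keto ester.
- Comparison: better in oxygenation pattern, poorer in chemoselectivity beside flavan 2, and expected to be three to four steps longer around the key step.

**Alternative 3:** The cut is Cg–Ca and Cc–Cb, which divides ring T into a five-atom unit on ring B and the Ca–Cb unit of an ynone that already holds the chain and ring A of flavan 1. In the forward step, Rh2(OAc)4 turns a formyl diazo ketone into a carbenoid, the formyl oxygen closes onto it to give a 2-benzopyrylium-4-olate, and this dipole adds to the ynone across its two ylide carbons to give the oxygen-bridged bicycle A3; opening the bridge gives the tropolone.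
- In its favour: it is the most convergent plan. Ring T, both of its oxygens and the skeleton of flavan 1 arrive in one step, which is better than the chosen plan in convergence and in oxygenation.
- In its favour: the bridgehead epimers converge, and C3 of flavan 1 can come from the chiral pool without resolution.
- Against it: a diazo ketone must be made on a pentasubstituted arene that already carries flavan 2, whose benzylic C–H bonds and ring A can react with the carbenoid.
- Against it: the orientation of the unsymmetrical ynone must place the acyl group on Ca and is not guaranteed.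
- Against it: C2 of flavan 1 is set late under substrate control, and both components are long to prepare.
- Comparison: convergence favours the alternative; predictability favours the chosen plan (one possible enolate, a symmetrical two-carbon partner, no regiochemical question). The total step count is expected to be similar or higher for the alternative.

Key step: step 11

Assumption: 1, 14 and 32 are bought as the benzyl ethers of 3,4-dihydroxybenzaldehyde, phloroglucinol and gallic acid; 3, 9, 11, 18 and 20 are bought as such.

Remark: intermediates 24 to 34 are written as the 6-oxygenated 5-oxo form of the benzotropolone and the target as the 5-hydroxy-6-oxo form; these are tautomers related by proton transfer between the neighbouring oxygens, so step 22 gives the target as written.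

Abbreviations in names: Bn = benzyl; TBS = tert-butyldimethylsilyl; Fl2 = the (2R,3R)-5,7-bis(benzyloxy)-3-(tert-butyldimethylsilyloxy)-3,4-dihydro-2H-chromen-2-yl group (flavan 2 with its silyl ether).

## Route

Step 1
Reactants: 1 3,4-bis(benzyloxy)benzaldehyde
Product: 2 2-bromo-4,5-bis(benzyloxy)benzaldehyde
Conditions: Br2, NaOAc, AcOH, rt
Reagents that add atoms: bromine, BrBr
Why: Electrophilic aromatic bromination; 3,4-dialkoxybenzaldehydes brominate para to the 3-alkoxy group and ortho to the formyl group, and this bromine later blocks the ring closure of step 3 from the wrong position and becomes the formyl carbon of flavan 2.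

Step 2
Reactants: 2 2-bromo-4,5-bis(benzyloxy)benzaldehyde, 3 Meldrum's acid
Product: 6 3-[2-bromo-4,5-bis(benzyloxy)phenyl]propanoic acid, via arylidene Meldrum's acid 4 (not isolated), via benzyl Meldrum's acid 5 (not isolated)
Conditions: HCO2H/Et3N (5:2), 95 °C; then aq. HCl
Reagents that add atoms: water, O
Why: One-flask Knoevenagel condensation, conjugate reduction by formate and hydrolysis–decarboxylation of the Meldrum's acid adduct, a known route from aryl aldehydes to 3-arylpropanoic acids that needs no hydrogenation and so spares the aryl bromide and the benzyl ethers.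

Step 3
Reactants: 6 3-[2-bromo-4,5-bis(benzyloxy)phenyl]propanoic acid
Product: 8 4-bromo-6,7-bis(benzyloxy)indan-1-one, via acid chloride 7 (not isolated)
Conditions: (COCl)2, DMF (cat.), CH2Cl2, 0 °C → rt; then SnCl4, CH2Cl2, −40 → 0 °C
Reagents that add atoms: none
Why: Intramolecular Friedel–Crafts acylation; with the other ortho position blocked by bromine the acylium ion can only close ortho to a benzyloxy group, which gives the 6,7-dioxygenated indanone, and no phloroglucinol ring is yet present to compete.

Step 4
Reactants: 8 4-bromo-6,7-bis(benzyloxy)indan-1-one, 9 carbon monoxide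
Product: 10 6,7-bis(benzyloxy)-1-oxoindane-4-carbaldehyde
Conditions: Pd(OAc)2 (1 mol%), PAd2(n-Bu) (3 mol%), TMEDA, CO/H2 (1:1, 5 bar), toluene, 100 °C
Reagents that add atoms: none
Why: Palladium-catalysed reductive carbonylation (formylation) of an aryl bromide: oxidative addition to zerovalent palladium, CO insertion and hydrogenolysis of the acyl complex; ketone and benzyl ethers are tolerated, whereas halogen–lithium exchange would attack the ketone.

Step 5
Reactants: 10 6,7-bis(benzyloxy)-1-oxoindane-4-carbaldehyde, 11 vinyl bromide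
Product: 12 racemic 6,7-bis(benzyloxy)-4-(1-hydroxyprop-2-en-1-yl)indan-1-one
Conditions: CrCl2 (4 equiv), NiCl2 (2 mol%), DMF/THF, rt
Reagents that add atoms: none
Why: Nozaki–Hiyama–Kishi vinylation; the vinylchromium species adds to aldehydes and leaves the aryl ketone untouched; the carbinol forms as a racemate and is resolved in step 6.

Step 6
Reactants: 12 racemic 6,7-bis(benzyloxy)-4-(1-hydroxyprop-2-en-1-yl)indan-1-one
Product: 13 6,7-bis(benzyloxy)-4-{(S)-hydroxy[(2R)-oxiran-2-yl]methyl}indan-1-one
Conditions: Ti(OiPr)4, L-(+)-diisopropyl tartrate, t-BuOOH (0.55 equiv), 4 Å molecular sieves, CH2Cl2, −20 °C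
Reagents that add atoms: tert-butyl hydroperoxide, CC(C)(C)OO
Why: Sharpless kinetic resolution by asymmetric epoxidation: with the L-(+)-tartrate the (R)-carbinol is epoxidised fast to the erythro epoxy alcohol (oxirane carbon R, the future C3; the carbinol descriptor becomes S only because the oxirane outranks the aryl group), while the (S)-enantiomer is left and separated.

Step 7
Reactants: 13 6,7-bis(benzyloxy)-4-{(S)-hydroxy[(2R)-oxiran-2-yl]methyl}indan-1-one, 14 3,5-bis(benzyloxy)phenol
Product: 15 6,7-bis(benzyloxy)-4-{(R)-[3,5-bis(benzyloxy)phenoxy][(2R)-oxiran-2-yl]methyl}indan-1-one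
Conditions: PPh3, diisopropyl azodicarboxylate, toluene, 0 °C → rt
Reagents that add atoms: none
Why: Mitsunobu etherification with SN2 inversion at the carbinol carbon (S → R), which sets the future C2; the erythro relation plus this inversion is what gives the 2,3-cis flavan, and the epoxide is inert to the neutral conditions.

Step 8
Reactants: 15 6,7-bis(benzyloxy)-4-{(R)-[3,5-bis(benzyloxy)phenoxy][(2R)-oxiran-2-yl]methyl}indan-1-one
Product: 16 6,7-bis(benzyloxy)-4-[(2R,3R)-5,7-bis(benzyloxy)-3-hydroxy-3,4-dihydro-2H-chromen-2-yl]indan-1-one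
Conditions: (CF3)2CHOH, 0 °C → rt
Reagents that add atoms: none
Why: Intramolecular Friedel–Crafts alkylation of an electron-rich arene by an epoxide, promoted by the hydrogen-bond-donor solvent; the ring A carbon ortho to the ether oxygen attacks the terminal epoxide carbon (6-endo), so C4–C4a forms, the oxygen stays on C3 with its configuration and C2 is untouched.

Step 9
Reactants: 16 6,7-bis(benzyloxy)-4-[(2R,3R)-5,7-bis(benzyloxy)-3-hydroxy-3,4-dihydro-2H-chromen-2-yl]indan-1-one
Product: 17 6,7-bis(benzyloxy)-4-Fl2-indan-1-one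
Conditions: t-BuMe2SiOTf, 2,6-lutidine, CH2Cl2, −78 → −20 °C
Reagents that add atoms: tert-butyldimethylsilyl triflate, CC(C)(C)[Si](C)(C)OS(=O)(=O)C(F)(F)F
Why: Silylation of the hindered secondary hydroxyl under non-enolising conditions; a base-mediated benzylation would enolise and C-alkylate the indanone, and the silyl ether keeps this hydroxyl distinct from that of flavan 1 until step 21.

Step 10
Reactants: 17 6,7-bis(benzyloxy)-4-Fl2-indan-1-one, 18 dimethyl carbonate
Product: 19 methyl 6,7-bis(benzyloxy)-4-Fl2-1-oxoindane-2-carboxylate (C2 epimers)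
Conditions: NaH, THF, 65 °C; AcOH quench
Reagents that add atoms: none
Why: Crossed Claisen condensation (C-acylation of the ketone enolate), driven by formation of the stabilised β-keto ester enolate; C2 is the only enolisable position, and the epimer mixture does not matter because C2 becomes sp2 in step 11.

Step 11
Reactants: 19 methyl 6,7-bis(benzyloxy)-4-Fl2-1-oxoindane-2-carboxylate, 20 acetylene
Product: 22 methyl 3,4-bis(benzyloxy)-1-Fl2-5-oxo-6,9-dihydro-5H-benzo[7]annulene-8-carboxylate, via fused cyclobutenol 21 (not isolated)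
Conditions: [ReBr(CO)3(thf)]2 (5 mol%), benzyl isocyanide (10 mol%), acetylene (1 atm), toluene, 50 °C
Reagents that add atoms: none
Why: The β-keto ester is taken up by the monovalent rhenium carbonyl as a rhenium enolate whose α-carbon (Ca) adds to coordinated acetylene, forming Ca–Cb and an alkenyl–rhenium species. Its metal-bearing carbon (Cc) then adds to the neighbouring aryl ketone carbon Cd in a 4-exo closure, forming Cc–Cd and the cyclobutene-fused alkoxide 21. Retro-aldol cleavage of the strained Cd–Ca bond, with the ester taking the charge, converts the fused four/five system into the seven-membered ring, and protonation at Cc gives the conjugated ester 22, so the ring arises by two-carbon expansion and not by end-to-end cyclisation. The closest known reaction type is the rhenium-catalysed insertion of terminal alkynes into the ketone–α-carbon bond of cyclic β-keto esters, of which acetylene is the parent alkyne. No stereocentre is formed and the C2 centre of 19 is erased. The selectivity needed is cleavage of exactly the Cd–Ca bond: only this bond lies between the enolisable ester carbon and the ketone, the aryl ketone cannot enolise towards ring B so a single enolate exists, and acetylene is symmetrical so no regiochemical question arises. A double-bond isomer conjugated to the ketone would be carried on, since both isomers give the same dienol in step 12.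

Step 12
Reactants: 22 methyl 3,4-bis(benzyloxy)-1-Fl2-5-oxo-6,9-dihydro-5H-benzo[7]annulene-8-carboxylate
Product: 24 methyl 3,4-bis(benzyloxy)-1-Fl2-6-hydroxy-5-oxo-5H-benzo[7]annulene-8-carboxylate, via 5,6-dione 23 (not isolated)
Conditions: SeO2 (1.1 equiv), 1,4-dioxane/H2O (30:1), 70 °C
Reagents that add atoms: selenium dioxide, O=[Se]=O
Why: Riley oxidation: the enol of the ketone, easily formed because Cc is also allylic to the unsaturated ester, attacks SeO2 and the selenium ester collapses to the 5,6-dione 23, which enolises through the diene with loss of a C9 hydrogen to the aromatic benzotropolone.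

Step 13
Reactants: 24 methyl 3,4-bis(benzyloxy)-1-Fl2-6-hydroxy-5-oxo-5H-benzo[7]annulene-8-carboxylate
Product: 25 3,4-bis(benzyloxy)-1-Fl2-6-hydroxy-8-(hydroxymethyl)-5H-benzo[7]annulen-5-one
Conditions: i-Bu2AlH (4.5 equiv), CH2Cl2, −78 → −20 °C; aq. potassium sodium tartrate
Reagents that add atoms: none
Why: Hydride reduction of the conjugated ester to the primary alcohol; the first equivalent of i-Bu2AlH deprotonates the tropolone to an aluminium tropolonate, an electron-rich chelate that hydride does not attack, so the ring carbonyl is protected as its own salt.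

Step 14
Reactants: 25 3,4-bis(benzyloxy)-1-Fl2-6-hydroxy-8-(hydroxymethyl)-5H-benzo[7]annulen-5-one
Product: 26 3,4,6-tris(benzyloxy)-1-Fl2-8-(hydroxymethyl)-5H-benzo[7]annulen-5-one
Conditions: BnBr, K2CO3, DMF, rt
Reagents that add atoms: benzyl bromide, BrCc1ccccc1
Why: Williamson O-alkylation of the acidic tropolone hydroxyl; carbonate does not deprotonate the primary alcohol, the oxygen on C6 is alkylated because this keeps ring B benzenoid and avoids the peri benzyloxy group, and the regioisomeric ether would converge at step 22.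

Step 15
Reactants: 26 3,4,6-tris(benzyloxy)-1-Fl2-8-(hydroxymethyl)-5H-benzo[7]annulen-5-one
Product: 27 3,4,6-tris(benzyloxy)-1-Fl2-5-oxo-5H-benzo[7]annulene-8-carbaldehyde
Conditions: Dess–Martin periodinane, CH2Cl2, 0 °C → rt
Reagents that add atoms: none
Why: Dess–Martin oxidation of the primary allylic-type alcohol to the aldehyde under neutral, non-chelating conditions that leave the silyl ether, benzyl ethers and alkoxytropone alone.

Step 16
Reactants: 27 3,4,6-tris(benzyloxy)-1-Fl2-5-oxo-5H-benzo[7]annulene-8-carbaldehyde, 11 vinyl bromide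
Product: 28 3,4,6-tris(benzyloxy)-1-Fl2-8-(1-hydroxyprop-2-en-1-yl)-5H-benzo[7]annulen-5-one (both carbinol epimers)
Conditions: CrCl2 (4 equiv), NiCl2 (2 mol%), DMF/THF, rt
Reagents that add atoms: none
Why: Nozaki–Hiyama–Kishi vinylation, chosen because it adds to the aldehyde only and spares the alkoxytropone carbonyl that a Grignard reagent could attack; the existing stereocentres are remote, so both carbinol epimers form.

Step 17
Reactants: 28 3,4,6-tris(benzyloxy)-1-Fl2-8-(1-hydroxyprop-2-en-1-yl)-5H-benzo[7]annulen-5-one
Product: 29 3,4,6-tris(benzyloxy)-1-Fl2-8-{(S)-hydroxy[(2R)-oxiran-2-yl]methyl}-5H-benzo[7]annulen-5-one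
Conditions: Ti(OiPr)4, L-(+)-diisopropyl tartrate, t-BuOOH (0.55 equiv), 4 Å molecular sieves, CH2Cl2, −20 °C
Reagents that add atoms: tert-butyl hydroperoxide, CC(C)(C)OO
Why: Sharpless asymmetric epoxidation used as a reagent-controlled resolution: the (R)-carbinol epimer is epoxidised on the vinyl group to the erythro epoxy alcohol (oxirane carbon R, the future C3 of flavan 1), the (S)-epimer is left and separated, and the electron-poor tropone double bonds are poor partners for the electrophilic titanium peroxide.

Step 18
Reactants: 29 3,4,6-tris(benzyloxy)-1-Fl2-8-{(S)-hydroxy[(2R)-oxiran-2-yl]methyl}-5H-benzo[7]annulen-5-one, 14 3,5-bis(benzyloxy)phenol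
Product: 30 3,4,6-tris(benzyloxy)-1-Fl2-8-{(R)-[3,5-bis(benzyloxy)phenoxy][(2R)-oxiran-2-yl]methyl}-5H-benzo[7]annulen-5-one
Conditions: PPh3, diisopropyl azodicarboxylate, toluene, 0 °C → rt
Reagents that add atoms: none
Why: Mitsunobu etherification with SN2 inversion (S → R) that sets the future C2 of flavan 1; the tropolone oxygen is benzylated and so cannot act as the acidic partner.

Step 19
Reactants: 30 3,4,6-tris(benzyloxy)-1-Fl2-8-{(R)-[3,5-bis(benzyloxy)phenoxy][(2R)-oxiran-2-yl]methyl}-5H-benzo[7]annulen-5-one
Product: 31 3,4,6-tris(benzyloxy)-8-[(2R,3R)-5,7-bis(benzyloxy)-3-hydroxy-3,4-dihydro-2H-chromen-2-yl]-1-Fl2-5H-benzo[7]annulen-5-one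
Conditions: (CF3)2CHOH, 0 °C → rt
Reagents that add atoms: none
Why: Intramolecular Friedel–Crafts alkylation of the phloroglucinol-type ring by the terminal epoxide carbon (6-endo), as in step 8; C3 keeps its oxygen and configuration, C2 is untouched, and the 2R,3R cis flavan results.

Step 20
Reactants: 31 3,4,6-tris(benzyloxy)-8-[(2R,3R)-5,7-bis(benzyloxy)-3-hydroxy-3,4-dihydro-2H-chromen-2-yl]-1-Fl2-5H-benzo[7]annulen-5-one, 32 3,4,5-tris(benzyloxy)benzoic acid
Product: 33 (2R,3R)-5,7-bis(benzyloxy)-2-[3,4,6-tris(benzyloxy)-1-Fl2-5-oxo-5H-benzo[7]annulen-8-yl]-3,4-dihydro-2H-chromen-3-yl 3,4,5-tris(benzyloxy)benzoate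
Conditions: EDC·HCl, DMAP, CH2Cl2, rt
Reagents that add atoms: none
Why: Steglich-type carbodiimide esterification of the only free hydroxyl in the molecule; the hydroxyl of flavan 2 is silylated, so the gallate can go nowhere else, and no stereocentre is touched.

Step 21
Reactants: 33 (2R,3R)-5,7-bis(benzyloxy)-2-[3,4,6-tris(benzyloxy)-1-Fl2-5-oxo-5H-benzo[7]annulen-8-yl]-3,4-dihydro-2H-chromen-3-yl 3,4,5-tris(benzyloxy)benzoate
Product: 34 (2R,3R)-5,7-bis(benzyloxy)-2-{3,4,6-tris(benzyloxy)-1-[(2R,3R)-5,7-bis(benzyloxy)-3-hydroxy-3,4-dihydro-2H-chromen-2-yl]-5-oxo-5H-benzo[7]annulen-8-yl}-3,4-dihydro-2H-chromen-3-yl 3,4,5-tris(benzyloxy)benzoate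
Conditions: HF·pyridine, THF/pyridine, 0 °C → rt
Reagents that add atoms: none
Why: Fluoride cleavage of the silyl ether under buffered, mildly acidic conditions that leave the ester, the benzyl ethers and the alkoxytropone intact; the two 3-oxygens cannot exchange the acyl group because they sit on different flavans.

Step 22
Reactants: 34 (2R,3R)-5,7-bis(benzyloxy)-2-{3,4,6-tris(benzyloxy)-1-[(2R,3R)-5,7-bis(benzyloxy)-3-hydroxy-3,4-dihydro-2H-chromen-2-yl]-5-oxo-5H-benzo[7]annulen-8-yl}-3,4-dihydro-2H-chromen-3-yl 3,4,5-tris(benzyloxy)benzoate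
Product: 35 the target (benzotropolone bearing flavan 2 with free 3-hydroxyl and flavan 1 as its 3-O-gallate, all four centres R)
Conditions: H2 (1 atm), Pd(OH)2/C, THF/MeOH, rt
Reagents that add atoms: none
Why: Catalytic hydrogenolysis of the nine aryl benzyl ethers and the tropolone benzyl ether under neutral conditions; the ester, the ring ethers and the four stereocentres are not affected, and the freed tropolone is the target tautomer.

## Compound list

1 | 3,4-bis(benzyloxy)benzaldehyde | O=Cc1ccc(OCc2ccccc2)c(OCc2ccccc2)c1 | starting material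
2 | 2-bromo-4,5-bis(benzyloxy)benzaldehyde | O=Cc1cc(OCc2ccccc2)c(OCc2ccccc2)cc1Br | intermediate
3 | Meldrum's acid (2,2-dimethyl-1,3-dioxane-4,6-dione) | CC1(C)OC(=O)CC(=O)O1 | starting material
4 | 5-[2-bromo-4,5-bis(benzyloxy)benzylidene]-2,2-dimethyl-1,3-dioxane-4,6-dione | CC1(C)OC(=O)C(=Cc2cc(OCc3ccccc3)c(OCc3ccccc3)cc2Br)C(=O)O1 | intermediate (not isolated)
5 | 5-[2-bromo-4,5-bis(benzyloxy)benzyl]-2,2-dimethyl-1,3-dioxane-4,6-dione | CC1(C)OC(=O)C(Cc2cc(OCc3ccccc3)c(OCc3ccccc3)cc2Br)C(=O)O1 | intermediate (not isolated)
6 | 3-[2-bromo-4,5-bis(benzyloxy)phenyl]propanoic acid | OC(=O)CCc1cc(OCc2ccccc2)c(OCc2ccccc2)cc1Br | intermediate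
7 | 3-[2-bromo-4,5-bis(benzyloxy)phenyl]propanoyl chloride | ClC(=O)CCc1cc(OCc2ccccc2)c(OCc2ccccc2)cc1Br | intermediate (not isolated)
8 | 4-bromo-6,7-bis(benzyloxy)indan-1-one | O=C1CCc2c(Br)cc(OCc3ccccc3)c(OCc3ccccc3)c21 | intermediate
9 | carbon monoxide | [C-]#[O+] | starting material
10 | 6,7-bis(benzyloxy)-1-oxoindane-4-carbaldehyde | O=Cc1cc(OCc2ccccc2)c(OCc2ccccc2)c2C(=O)CCc12 | intermediate
11 | vinyl bromide | C=CBr | starting material
12 | racemic 6,7-bis(benzyloxy)-4-(1-hydroxyprop-2-en-1-yl)indan-1-one | C=CC(O)c1cc(OCc2ccccc2)c(OCc2ccccc2)c2C(=O)CCc12 | intermediate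
13 | 6,7-bis(benzyloxy)-4-{(S)-hydroxy[(2R)-oxiran-2-yl]methyl}indan-1-one | O[C@H]([C@H]1CO1)c1cc(OCc2ccccc2)c(OCc2ccccc2)c2C(=O)CCc12 | intermediate
14 | 3,5-bis(benzyloxy)phenol | Oc1cc(OCc2ccccc2)cc(OCc2ccccc2)c1 | starting material
15 | 6,7-bis(benzyloxy)-4-{(R)-[3,5-bis(benzyloxy)phenoxy][(2R)-oxiran-2-yl]methyl}indan-1-one | c1ccccc1COc1cc(OCc2ccccc2)cc(O[C@@H]([C@H]2CO2)c2cc(OCc3ccccc3)c(OCc3ccccc3)c3C(=O)CCc23)c1 | intermediate
16 | 6,7-bis(benzyloxy)-4-[(2R,3R)-5,7-bis(benzyloxy)-3-hydroxy-3,4-dihydro-2H-chromen-2-yl]indan-1-one | O=C1CCc2c([C@H]3Oc4cc(OCc5ccccc5)cc(OCc5ccccc5)c4C[C@H]3O)cc(OCc3ccccc3)c(OCc3ccccc3)c21 | intermediate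
17 | 6,7-bis(benzyloxy)-4-Fl2-indan-1-one | O=C1CCc2c([C@H]3Oc4cc(OCc5ccccc5)cc(OCc5ccccc5)c4C[C@H]3O[Si](C)(C)C(C)(C)C)cc(OCc3ccccc3)c(OCc3ccccc3)c21 | intermediate
18 | dimethyl carbonate | COC(=O)OC | starting material
19 | methyl 6,7-bis(benzyloxy)-4-Fl2-1-oxoindane-2-carboxylate (C2 epimers) | COC(=O)C1Cc2c([C@H]3Oc4cc(OCc5ccccc5)cc(OCc5ccccc5)c4C[C@H]3O[Si](C)(C)C(C)(C)C)cc(OCc3ccccc3)c(OCc3ccccc3)c2C1=O | intermediate (key-step precursor)
20 | acetylene | C#C | starting material
21 | cyclobutene-fused indanol (a rhenium alkoxide in the flask, written as the alcohol): four-membered ring Ca–Cb=Cc–Cd(OH) fused on the old C1–C2 bond of 19, ring-fusion centres undefined | COC(=O)C12Cc3c([C@H]4Oc5cc(OCc6ccccc6)cc(OCc6ccccc6)c5C[C@H]4O[Si](C)(C)C(C)(C)C)cc(OCc4ccccc4)c(OCc4ccccc4)c3C1(O)C=C2 | intermediate (not isolated)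
22 | methyl 3,4-bis(benzyloxy)-1-Fl2-5-oxo-6,9-dihydro-5H-benzo[7]annulene-8-carboxylate | COC(=O)C1=CCC(=O)c2c(OCc3ccccc3)c(OCc3ccccc3)cc([C@H]3Oc4cc(OCc5ccccc5)cc(OCc5ccccc5)c4C[C@H]3O[Si](C)(C)C(C)(C)C)c2C1 | intermediate (key-step product)
23 | methyl 3,4-bis(benzyloxy)-1-Fl2-5,6-dioxo-6,9-dihydro-5H-benzo[7]annulene-8-carboxylate | COC(=O)C1=CC(=O)C(=O)c2c(OCc3ccccc3)c(OCc3ccccc3)cc([C@H]3Oc4cc(OCc5ccccc5)cc(OCc5ccccc5)c4C[C@H]3O[Si](C)(C)C(C)(C)C)c2C1 | intermediate (not isolated)
24 | methyl 3,4-bis(benzyloxy)-1-Fl2-6-hydroxy-5-oxo-5H-benzo[7]annulene-8-carboxylate | COC(=O)C1=Cc2c([C@H]3Oc4cc(OCc5ccccc5)cc(OCc5ccccc5)c4C[C@H]3O[Si](C)(C)C(C)(C)C)cc(OCc3ccccc3)c(OCc3ccccc3)c2C(=O)C(O)=C1 | intermediate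
25 | 3,4-bis(benzyloxy)-1-Fl2-6-hydroxy-8-(hydroxymethyl)-5H-benzo[7]annulen-5-one | OCC1=Cc2c([C@H]3Oc4cc(OCc5ccccc5)cc(OCc5ccccc5)c4C[C@H]3O[Si](C)(C)C(C)(C)C)cc(OCc3ccccc3)c(OCc3ccccc3)c2C(=O)C(O)=C1 | intermediate
26 | 3,4,6-tris(benzyloxy)-1-Fl2-8-(hydroxymethyl)-5H-benzo[7]annulen-5-one | OCC1=Cc2c([C@H]3Oc4cc(OCc5ccccc5)cc(OCc5ccccc5)c4C[C@H]3O[Si](C)(C)C(C)(C)C)cc(OCc3ccccc3)c(OCc3ccccc3)c2C(=O)C(OCc2ccccc2)=C1 | intermediate
27 | 3,4,6-tris(benzyloxy)-1-Fl2-5-oxo-5H-benzo[7]annulene-8-carbaldehyde | O=CC1=Cc2c([C@H]3Oc4cc(OCc5ccccc5)cc(OCc5ccccc5)c4C[C@H]3O[Si](C)(C)C(C)(C)C)cc(OCc3ccccc3)c(OCc3ccccc3)c2C(=O)C(OCc2ccccc2)=C1 | intermediate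
28 | 3,4,6-tris(benzyloxy)-1-Fl2-8-(1-hydroxyprop-2-en-1-yl)-5H-benzo[7]annulen-5-one (both carbinol epimers) | C=CC(O)C1=Cc2c([C@H]3Oc4cc(OCc5ccccc5)cc(OCc5ccccc5)c4C[C@H]3O[Si](C)(C)C(C)(C)C)cc(OCc3ccccc3)c(OCc3ccccc3)c2C(=O)C(OCc2ccccc2)=C1 | intermediate
29 | 3,4,6-tris(benzyloxy)-1-Fl2-8-{(S)-hydroxy[(2R)-oxiran-2-yl]methyl}-5H-benzo[7]annulen-5-one | O[C@H]([C@H]1CO1)C1=Cc2c([C@H]3Oc4cc(OCc5ccccc5)cc(OCc5ccccc5)c4C[C@H]3O[Si](C)(C)C(C)(C)C)cc(OCc3ccccc3)c(OCc3ccccc3)c2C(=O)C(OCc2ccccc2)=C1 | intermediate
30 | 3,4,6-tris(benzyloxy)-1-Fl2-8-{(R)-[3,5-bis(benzyloxy)phenoxy][(2R)-oxiran-2-yl]methyl}-5H-benzo[7]annulen-5-one | c1ccccc1COc1cc(OCc2ccccc2)cc(O[C@@H]([C@H]2CO2)C2=Cc3c([C@H]4Oc5cc(OCc6ccccc6)cc(OCc6ccccc6)c5C[C@H]4O[Si](C)(C)C(C)(C)C)cc(OCc4ccccc4)c(OCc4ccccc4)c3C(=O)C(OCc3ccccc3)=C2)c1 | intermediate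
31 | 3,4,6-tris(benzyloxy)-8-[(2R,3R)-5,7-bis(benzyloxy)-3-hydroxy-3,4-dihydro-2H-chromen-2-yl]-1-Fl2-5H-benzo[7]annulen-5-one | O[C@@H]1Cc2c(OCc3ccccc3)cc(OCc3ccccc3)cc2O[C@@H]1C1=Cc2c([C@H]3Oc4cc(OCc5ccccc5)cc(OCc5ccccc5)c4C[C@H]3O[Si](C)(C)C(C)(C)C)cc(OCc3ccccc3)c(OCc3ccccc3)c2C(=O)C(OCc2ccccc2)=C1 | intermediate
32 | 3,4,5-tris(benzyloxy)benzoic acid | OC(=O)c1cc(OCc2ccccc2)c(OCc2ccccc2)c(OCc2ccccc2)c1 | starting material
33 | (2R,3R)-5,7-bis(benzyloxy)-2-[3,4,6-tris(benzyloxy)-1-Fl2-5-oxo-5H-benzo[7]annulen-8-yl]-3,4-dihydro-2H-chromen-3-yl 3,4,5-tris(benzyloxy)benzoate | O=C(O[C@@H]1Cc2c(OCc3ccccc3)cc(OCc3ccccc3)cc2O[C@@H]1C1=Cc2c([C@H]3Oc4cc(OCc5ccccc5)cc(OCc5ccccc5)c4C[C@H]3O[Si](C)(C)C(C)(C)C)cc(OCc3ccccc3)c(OCc3ccccc3)c2C(=O)C(OCc2ccccc2)=C1)c1cc(OCc2ccccc2)c(OCc2ccccc2)c(OCc2ccccc2)c1 | intermediate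
34 | (2R,3R)-5,7-bis(benzyloxy)-2-{3,4,6-tris(benzyloxy)-1-[(2R,3R)-5,7-bis(benzyloxy)-3-hydroxy-3,4-dihydro-2H-chromen-2-yl]-5-oxo-5H-benzo[7]annulen-8-yl}-3,4-dihydro-2H-chromen-3-yl 3,4,5-tris(benzyloxy)benzoate | O=C(O[C@@H]1Cc2c(OCc3ccccc3)cc(OCc3ccccc3)cc2O[C@@H]1C1=Cc2c([C@H]3Oc4cc(OCc5ccccc5)cc(OCc5ccccc5)c4C[C@H]3O)cc(OCc3ccccc3)c(OCc3ccccc3)c2C(=O)C(OCc2ccccc2)=C1)c1cc(OCc2ccccc2)c(OCc2ccccc2)c(OCc2ccccc2)c1 | intermediate
35 | target: benzotropolone with (2R,3R)-flavan-3-ol (flavan 2) on ring B and (2R,3R)-flavan-3-yl 3,4,5-trihydroxybenzoate (flavan 1) on Ca | O=C(O[C@@H]1Cc2c(O)cc(O)cc2O[C@@H]1c1cc(=O)c(O)c2c(O)c(O)cc([C@H]3Oc4cc(O)cc(O)c4C[C@H]3O)c2c1)c1cc(O)c(O)c(O)c1 | target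

## Step count and least certain steps

Total: 22 steps. Longest linear sequence: 22 steps (1 → 35); 3, 9, 11, 14, 18, 20 and 32 enter as bought components. Steps 6 and 17 are resolutions and cannot deliver more than half of the material; this is a known cost, not an uncertainty.

**Step 11 (key step).** Acetylene is the smallest and most weakly bound alkyne of its class. Alkyne oligomerisation on rhenium, or arrest after simple α-vinylation because the alkenyl–metal carbon does not add to the hindered aryl ketone beside the peri benzyloxy group, may outrun the ring expansion. Fallback, from 19 back to 22: 19 is treated with tert-butyl propiolate and catalytic Cs2CO3 in MeCN. This is the anionic form of the same ring expansion (conjugate addition of the enolate, aldol closure to a cyclobutenolate, retro-aldol), a known reaction of cyclic β-keto esters with acetylenic esters. It gives 6-tert-butyl 8-methyl 3,4-bis(benzyloxy)-1-Fl2-5-oxo-6,9-dihydro-5H-benzo[7]annulene-6,8-dicarboxylate F1, in which the extra ester sits on Cc as a β-keto tert-butyl ester. Catalytic p-toluenesulfonic acid in warm toluene removes it by loss of isobutene and decarboxylation and gives 22.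

**Step 12.** Over-oxidation, competing allylic oxidation at the benzylic C9 methylene, or selenium transfer to the electron-rich ring A may erode the oxygenation at Cc. Fallback, from 22 back to 24: the extended enolate of 22 is formed with LiN(SiMe3)2 in THF at −78 °C and hydroxylated at its α-carbon with 2-(phenylsulfonyl)-3-phenyloxaziridine. This gives methyl 3,4-bis(benzyloxy)-1-Fl2-6-hydroxy-5-oxo-6,9-dihydro-5H-benzo[7]annulene-8-carboxylate F2. Dess–Martin oxidation of F2 gives the dione 23, which tautomerises to 24.

**Step 13.** Hydride attack on the tropolone ring may occur if the aluminium tropolonate forms incompletely or is itself reduced. Fallback, from 24 back to 25: the ester is saponified with LiOH in aqueous THF (the lithium tropolonate is inert to hydroxide) to 3,4-bis(benzyloxy)-1-Fl2-6-hydroxy-5-oxo-5H-benzo[7]annulene-8-carboxylic acid F3. The acid is reduced with BH3·THF at 0 °C, an electrophilic hydride that prefers carboxylic acids to ketones, to give 25.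

**Step 18.** Stereochemical fidelity may be lost through ionisation of the activated carbinol, or the coupling may be sluggish at a hindered alcohol so that hydrazide alkylation or dehydration competes. The same concern, to a lesser degree, applies to step 7. Fallback, from 29 back to 30: the hydroxyl is first turned into a leaving group with methanesulfonyl chloride and Et3N in CH2Cl2 at −20 °C, giving (S)-[3,4,6-tris(benzyloxy)-1-Fl2-5-oxo-5H-benzo[7]annulen-8-yl][(2R)-oxiran-2-yl]methyl methanesulfonate F4. F4 is displaced with inversion by the caesium phenoxide of 14 (Cs2CO3, DMF, 0 °C) to give 30.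

**Step 3.** The stoichiometric Lewis acid may remove the benzyl group peri to the new ketone by chelation, and closure onto a ring deactivated by bromine may be slow. Fallback, from 2 (with 3) back to 8: 2 and 3 are condensed under organocatalytic reductive conditions (Hantzsch ester, L-proline, EtOH) so that the benzyl Meldrum's acid 5 is isolated. 5 is cyclised with catalytic Sc(OTf)3 in MeNO2 at 100 °C, a Friedel–Crafts acylation by the Meldrum's acid itself with loss of acetone and CO2, to give 8. This fallback makes no compound outside the list (F0).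

## Further compounds

F0 | step 3 | none | none
F1 | step 11 | 6-tert-butyl 8-methyl 3,4-bis(benzyloxy)-1-Fl2-5-oxo-6,9-dihydro-5H-benzo[7]annulene-6,8-dicarboxylate (C6 epimers) | COC(=O)C1=CC(C(=O)OC(C)(C)C)C(=O)c2c(OCc3ccccc3)c(OCc3ccccc3)cc([C@H]3Oc4cc(OCc5ccccc5)cc(OCc5ccccc5)c4C[C@H]3O[Si](C)(C)C(C)(C)C)c2C1
F2 | step 12 | methyl 3,4-bis(benzyloxy)-1-Fl2-6-hydroxy-5-oxo-6,9-dihydro-5H-benzo[7]annulene-8-carboxylate (C6 epimers) | COC(=O)C1=CC(O)C(=O)c2c(OCc3ccccc3)c(OCc3ccccc3)cc([C@H]3Oc4cc(OCc5ccccc5)cc(OCc5ccccc5)c4C[C@H]3O[Si](C)(C)C(C)(C)C)c2C1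
F3 | step 13 | 3,4-bis(benzyloxy)-1-Fl2-6-hydroxy-5-oxo-5H-benzo[7]annulene-8-carboxylic acid | OC(=O)C1=Cc2c([C@H]3Oc4cc(OCc5ccccc5)cc(OCc5ccccc5)c4C[C@H]3O[Si](C)(C)C(C)(C)C)cc(OCc3ccccc3)c(OCc3ccccc3)c2C(=O)C(O)=C1
F4 | step 18 | (S)-[3,4,6-tris(benzyloxy)-1-Fl2-5-oxo-5H-benzo[7]annulen-8-yl][(2R)-oxiran-2-yl]methyl methanesulfonate | CS(=O)(=O)O[C@H]([C@H]1CO1)C1=Cc2c([C@H]3Oc4cc(OCc5ccccc5)cc(OCc5ccccc5)c4C[C@H]3O[Si](C)(C)C(C)(C)C)cc(OCc3ccccc3)c(OCc3ccccc3)c2C(=O)C(OCc2ccccc2)=C1
A1 | alternative 1 | perbenzylated target with the C3 hydroxyl of flavan 2 free (flavan 1 as its tris(benzyloxy)benzoate, tropolone as benzyl ether) | O=c1cc([C@H]2Oc3cc(OCc4ccccc4)cc(OCc4ccccc4)c3C[C@H]2OC(=O)c2cc(OCc3ccccc3)c(OCc3ccccc3)c(OCc3ccccc3)c2)cc2c([C@H]3Oc4cc(OCc5ccccc5)cc(OCc5ccccc5)c4C[C@H]3O)cc(OCc3ccccc3)c(OCc3ccccc3)c2c1OCc1ccccc1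
A2 | alternative 2 | gem-dibromocyclopropane adduct of the bis(silyloxy)dihydronaphthalene carrying benzylated flavan 2 (all seven carbons of ring T present) | CC(C)(C)[Si](C)(C)OC1C(O[Si](C)(C)C(C)(C)C)C2C(c3c([C@H]4Oc5cc(OCc6ccccc6)cc(OCc6ccccc6)c5C[C@H]4OCc4ccccc4)cc(OCc4ccccc4)c(OCc4ccccc4)c31)C2(Br)Br
A3 | alternative 3 | benzo-fused 8-oxabicyclo[3.2.1]octadienone carrying benzylated flavan 2 and the acyl chain of flavan 1 (bridgehead epimers) | O=C1C2OC(c3c1c(OCc1ccccc1)c(OCc1ccccc1)cc3[C@H]1Oc3cc(OCc4ccccc4)cc(OCc4ccccc4)c3C[C@H]1OCc1ccccc1)C(C(=O)[C@H](OCOC)Cc1c(O[Si](C)(C)C(C)(C)C)cc(OCc3ccccc3)cc1OCc1ccccc1)=C2
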